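The 14-membered carbocycle is cut between the ketone carbon (C11) and its ring CH2 neighbour (C10). The key step exploits the γ-hydroxy ketone O8–C8–C9–C10–C11=O of this ring, read as a hydrated cycloalkyne: ring-closing alkyne metathesis of a diyne forms C10≡C11 and the macrocycle in one operation, and the tertiary hydroxyl on C8 later delivers the carbonyl oxygen to C11 alone (transannular 5-endo hydroalkoxylation, hydrolysis). The metathesis precursor is a diyne that already carries the oxolane and the α-methylene ε-lactone; it is assembled from (R)-carvone and (R)-linalool by an aldol union and a retro-Claisen opening of the carvone ring.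

Key step: step 20

Remark: atom labels follow cembrane numbering of the target – C1 ring CH bonded to acrylate carbon C15 (C16 lactone C=O, C17 exocyclic CH2); C2 CH2; C3 CHOH; C4 and C7 the oxolane carbons; C8 C(CH3)OH; C9, C10 CH2; C11 C=O; C12 the O–C(CH3) carbon of the lactone; C13, C14 CH2. Intermediates keep these labels.

**Carvone part (C1, C2, C11–C17)**

Step 1
Reactants: 1 (R)-(−)-carvone
Product: 2 carvone oxide (1R,4R,6R)-1-methyl-4-(prop-1-en-2-yl)-7-oxabicyclo[4.1.0]heptan-2-one
Conditions: H2O2 (35% aq.), NaOH (cat.), MeOH, 0 °C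
Reagents that add atoms: hydrogen peroxide OO
Why: Weitz–Scheffer nucleophilic epoxidation: hydroperoxide adds to the enone β-carbon (C13) anti to the isopropenyl group on C1 and closes onto C12, so the C12–O bond that later becomes the lactone C–O bond is set trans to the side chain (12R), while the unactivated isopropenyl alkene does not react.

Step 2
Reactants: 2 carvone oxide
Product: 3 diol (1R,4R)-1-methyl-4-(prop-1-en-2-yl)cyclohexane-1,2-diol as both C2 epimers
Conditions: LiAlH4, Et2O, 0 °C → rt
Reagents that add atoms: none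
Why: Hydride reduction of the ketone followed by reductive opening of the resulting 2,3-epoxy alkoxide at its secondary carbon C13 (less hindered, trans-diaxial mode) should leave the tertiary C12–O bond with its configuration; both C11 carbinol epimers are oxidized in step 3.

Step 3
Reactants: 3 diol
Product: 4 hydroxy ketone (2R,5R)-2-hydroxy-2-methyl-5-(prop-1-en-2-yl)cyclohexan-1-one
Conditions: SO3·pyridine, DMSO, i-Pr2NEt, CH2Cl2, 0 °C
Reagents that add atoms: none
Why: Parikh–Doering oxidation touches only the secondary alcohol, cannot cleave the glycol and leaves the alkene and the tertiary carbinol C12 unchanged.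

Step 4
Reactants: 4 hydroxy ketone
Product: 5 silyl ketone (2R,5R)-2-methyl-5-(prop-1-en-2-yl)-2-(triethylsilyloxy)cyclohexan-1-one
Conditions: Et3SiOTf, 2,6-lutidine, CH2Cl2, −78 → 0 °C
Reagents that add atoms: triethylsilyl triflate CC[Si](CC)(CC)OS(=O)(=O)C(F)(F)F
Why: Silylation with the silyl triflate is strong enough for the hindered tertiary α-ketol and masks O12, which otherwise would attack the side-chain carbonyl in step 12.

**Linalool part (C3–C10)**

Step 5
Reactants: 6 (R)-(−)-linalool
Product: 7 diol (2E,6R)-2,6-dimethylocta-2,7-diene-1,6-diol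
Conditions: SeO2 (cat.), t-BuOOH, CH2Cl2, 0 °C → rt
Reagents that add atoms: tert-butyl hydroperoxide CC(C)(C)OO; selenium dioxide (oxygen carrier) O=[Se]=O
Why: Riley allylic oxidation (ene reaction then 2,3-sigmatropic shift) of the electron-rich trisubstituted alkene occurs at the methyl group trans to the chain and gives the (E)-allylic alcohol, whereas the monosubstituted vinyl group is far less reactive.

Step 6
Reactants: 7 diol
Product: 9 oxolane diol (2R)-2-[(2S,5R)-5-ethenyl-5-methyloxolan-2-yl]propane-1,2-diol, via epoxy alcohol 8 (not isolated)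
Conditions: Ti(OiPr)4 (10 mol%), D-(−)-diethyl tartrate (12 mol%), t-BuOOH, 4 Å molecular sieves, CH2Cl2, −20 °C; then camphor-10-sulfonic acid (cat.), 0 °C
Reagents that add atoms: tert-butyl hydroperoxide CC(C)(C)OO
Why: Sharpless asymmetric epoxidation of the primary allylic alcohol with the D-tartrate should give the (2R,3R)-epoxy alcohol (C7 R, C8 R, reagent control), and acid then triggers 5-exo opening at C7 by the tertiary hydroxyl on C4 with inversion, which sets C7 (S), keeps C8 (R) with its own oxygen and places the two side chains on C4 and C7 cis on the oxolane.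

Step 7
Reactants: 9 oxolane diol
Product: 11 epoxide (2S,5R)-5-ethenyl-5-methyl-2-[(2R)-2-methyloxiran-2-yl]oxolane, via tosylate 10 (not isolated)
Conditions: TsCl, Et3N, Bu2SnO (cat.), CH2Cl2, 0 °C; then K2CO3, MeOH, rt
Reagents that add atoms: none
Why: Tin-acetal-catalysed monosulfonylation is selective for the primary hydroxyl and base then closes the epoxide by intramolecular Williamson etherification (3-exo) without touching the C8 stereocentre.

Step 8
Reactants: 11 epoxide
Product: 12 alkynol (2R)-2-[(2S,5R)-5-ethenyl-5-methyloxolan-2-yl]hex-4-yn-2-ol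
Conditions: 1-propynyllithium, THF–DMPU, 0 → 40 °C
Reagents that add atoms: 1-propynyllithium [Li]C#CC
Why: SN2 opening of the 2,2-disubstituted epoxide by the acetylide occurs only at the unsubstituted carbon C9, so C8 keeps its configuration and C10 enters as the inner carbon of a methyl-capped alkyne.

Step 9
Reactants: 12 alkynol
Product: 13 silyl ether of 12 at O8 (tert-butyldimethylsilyl)
Conditions: t-BuMe2SiOTf, 2,6-lutidine, CH2Cl2, 0 °C → rt
Reagents that add atoms: tert-butyldimethylsilyl triflate CC(C)(C)[Si](C)(C)OS(=O)(=O)C(F)(F)F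
Why: Silyl triflate silylation of the tertiary alcohol masks O8 so that it can neither attack the C3 carbonyl in step 12 nor bind the molybdenum alkylidyne in step 20.

Step 10
Reactants: 13 silyl ether
Product: 14 aldehyde (2R,5S)-5-[(2R)-2-(tert-butyldimethylsilyloxy)hex-4-yn-2-yl]-2-methyloxolane-2-carbaldehyde
Conditions: OsO4 (2 mol%), NaIO4, 2,6-lutidine, dioxane–H2O, rt
Reagents that add atoms: osmium tetroxide (oxygen carrier) O=[Os](=O)(=O)=O; sodium periodate [Na+].[O-]I(=O)(=O)=O
Why: Lemieux–Johnson oxidation: catalytic osmylation is much faster at the monosubstituted alkene than at the internal alkyne, and periodate cleaves the diol to the non-enolizable aldehyde with C4 intact.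

**Union and elaboration**

Step 11
Reactants: 5 silyl ketone; 14 aldehyde
Product: 15 aldol adduct (β-hydroxy ketone; new C2–C3 bond; epimers at C2 and C3)
Conditions: LiN(i-Pr)2, THF, −78 °C; then 14, −78 °C
Reagents that add atoms: none
Why: Directed aldol addition: ketone 5 can enolize only towards C2 because C12 is quaternary, and its lithium enolate adds to the non-enolizable aldehyde to form the C2–C3 bond; the two new centres are of no consequence because C3 is oxidized and C2 becomes a CH2 group in step 12.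

Step 12
Reactants: 15 aldol adduct
Product: 17 keto ester (C11 methyl ester; C3 ketone), via diketone 16 (not isolated)
Conditions: Dess–Martin periodinane, CH2Cl2, rt; filtration; then NaOMe (0.2 equiv), MeOH, 0 °C
Reagents that add atoms: methanol CO
Why: Dess–Martin oxidation gives the 2-acylcyclohexanone, which undergoes retro-Claisen ring cleavage by methoxide attack on the ring carbonyl C11 and loss of the C3 ketone enolate (the usual course for 2-acylcyclohexanones), so the C2–C11 bond of the carvone ring breaks, C11 becomes a methyl ester and C2 a CH2 group.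

Step 13
Reactants: 17 keto ester
Product: 18 hydroxy ester (3S alcohol)
Conditions: Zn(BH4)2, Et2O, −30 °C
Reagents that add atoms: none
Why: Chelation-controlled reduction: zinc ties the C3 carbonyl to the oxolane oxygen on C4 and hydride enters the five-membered chelate from the face of the C4 methyl group, away from the ring CH2 (C5) and the oxolane itself, which should give the (3S)-alcohol; the ester is not reduced by zinc borohydride.

Step 14
Reactants: 18 hydroxy ester
Product: 19 silyl ether of 18 at O3 (tert-butyldimethylsilyl)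
Conditions: t-BuMe2SiOTf, 2,6-lutidine, CH2Cl2, −40 → 0 °C
Reagents that add atoms: tert-butyldimethylsilyl triflate CC(C)(C)[Si](C)(C)OS(=O)(=O)C(F)(F)F
Why: Silylation of the hindered secondary alcohol with the silyl triflate blocks O3, which would otherwise form the six-membered lactone with C16 in step 19.

Step 15
Reactants: 19 silyl ether
Product: 21 terminal alkyne (C11≡CH on C12), via aldehyde 20 (not isolated)
Conditions: i-Bu2AlH (1.1 equiv), CH2Cl2, −78 °C; then MeOH, K2CO3, dimethyl (1-diazo-2-oxopropyl)phosphonate, −78 °C → rt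
Reagents that add atoms: dimethyl (1-diazo-2-oxopropyl)phosphonate CC(=O)C(=[N+]=[N-])P(=O)(OC)OC
Why: Partial reduction of the ester to the aldehyde (stable aluminium hemiacetal at −78 °C) followed in the same flask by Seyferth–Gilbert homologation with the Ohira–Bestmann reagent turns C11 into the inner carbon of a terminal alkyne; the aldehyde has no α-hydrogen, so C12 cannot epimerize.

Step 16
Reactants: 21 terminal alkyne
Product: 23 enal (CHO at C16), via allylic alcohol 22 (not isolated)
Conditions: SeO2 (cat.), t-BuOOH, CH2Cl2, rt; then MnO2, CH2Cl2, rt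
Reagents that add atoms: tert-butyl hydroperoxide CC(C)(C)OO; selenium dioxide (oxygen carrier) O=[Se]=O
Why: Riley allylic oxidation of the 1,1-disubstituted alkene takes place at its methyl group (preferred over the tertiary allylic C1–H and over propargylic C–H), and manganese dioxide then oxidizes the allylic alcohol to the 2-substituted acrolein.

Step 17
Reactants: 23 enal
Product: 24 acrylic acid (CO2H at C16)
Conditions: NaClO2, NaH2PO4, 2-methyl-2-butene, t-BuOH–H2O, 0 °C
Reagents that add atoms: sodium chlorite [Na+].[O-]Cl=O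
Why: Pinnick oxidation converts the enal into the 2-substituted acrylic acid under buffered conditions that leave alkynes, silyl ethers and the C1 centre untouched.

Step 18
Reactants: 24 acrylic acid
Product: 25 hydroxy acid (free O12–H)
Conditions: PPTS (cat.), MeOH, 0 °C → rt
Reagents that add atoms: none
Why: Acid-catalysed methanolysis removes the triethylsilyl ether much faster than the two tert-butyldimethylsilyl ethers, so only O12 is set free.

Step 19
Reactants: 25 hydroxy acid
Product: 27 lactone diyne (α-methylene ε-lactone closed), via mixed anhydride 26 (not isolated)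
Conditions: 2,4,6-Cl3C6H2COCl, Et3N, THF, rt; then DMAP, toluene (high dilution), 80 °C
Reagents that add atoms: none
Why: Yamaguchi lactonization: the mixed anhydride is opened by DMAP and the acylpyridinium is captured by the only free hydroxyl, the tertiary propargylic O12 (its alkynyl neighbour is sterically slim), which closes the seven-membered α-methylene lactone without involving a stereocentre.

Step 20
Reactants: 27 lactone diyne
Product: 28 cycloalkyne (C10≡C11 in the 14-membered ring)
Conditions: Mo(≡CC6H4OMe-4)(OSiPh3)3 (10 mol%), 4 Å and 5 Å molecular sieves, toluene (2 mM), 80 °C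
Reagents that add atoms: none
Why: The alkylidyne adds to the terminal alkyne at C11 ([2+2] cycloaddition to a molybdacyclobutadiene, cycloreversion) and the resulting C11 alkylidyne engages the C10≡C–CH3 alkyne of the same molecule, which forms the C10≡C11 bond and, after one more turnover, releases propyne that is taken up by the 5 Å sieves. The closest known reaction type is macrocyclic ring-closing alkyne metathesis of a diyne with one terminal and one methyl-capped alkyne by molybdenum alkylidynes bearing silanolate ligands. The step closes the 14-membered carbocycle as a cycloalkyne (macrocyclization, both alkyne carbons endocyclic), helped by the oxolane and the ε-lactone, which act as preformed turns. No stereocentre is formed or touched. The step needs ring closure instead of oligomerization (secured by high dilution and irreversible loss of propyne), chemoselectivity for alkynes over the acrylate (inherent to alkylidynes) and a catalyst that survives the terminal alkyne next to the hindered C12 (silanolate ligands, no free hydroxyl in the substrate). The new C10–C11 bond is the one that remains as the CH2–C(=O) bond of the target after step 22.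

Step 21
Reactants: 28 cycloalkyne
Product: 29 cycloalkyne diol (free O3–H and O8–H)
Conditions: HF·pyridine, pyridine, THF, 0 °C → rt
Reagents that add atoms: none
Why: Fluoride-mediated desilylation under buffered, slightly acidic conditions removes both tert-butyldimethylsilyl groups without opening or transposing the lactone.

Step 22
Reactants: 29 cycloalkyne diol
Product: 31 CNP0266269.2, via enol ether 30 (not isolated)
Conditions: Ph3PAuNTf2 (5 mol%), CH2Cl2, rt; then PPTS (cat.), THF–H2O, rt
Reagents that add atoms: water O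
Why: Gold-catalysed transannular hydroalkoxylation: the homopropargylic O8 adds 5-endo-dig to C11 (attack on C10 would need a four-membered ring, and the lactone carbonyl, locked s-trans in the seven-membered ring, cannot reach the alkyne), and mild acid hydrolysis of the cyclic enol ether returns O8 as the hydroxyl and leaves the ketone on C11.

**Compound list**

1 | (R)-(−)-carvone, (5R)-2-methyl-5-(prop-1-en-2-yl)cyclohex-2-en-1-one | C=C(C)[C@@H]1CC=C(C)C(=O)C1 | starting material
2 | carvone oxide, (1R,4R,6R)-1-methyl-4-(prop-1-en-2-yl)-7-oxabicyclo[4.1.0]heptan-2-one (epoxide trans to isopropenyl) | C=C(C)[C@@H]1C[C@H]2O[C@@]2(C)C(=O)C1 | intermediate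
3 | (1R,4R)-1-methyl-4-(prop-1-en-2-yl)cyclohexane-1,2-diol, both C2 epimers (tertiary OH trans to isopropenyl) | C=C(C)[C@@H]1CC[C@@](C)(O)C(O)C1 | intermediate
4 | (2R,5R)-2-hydroxy-2-methyl-5-(prop-1-en-2-yl)cyclohexan-1-one | C=C(C)[C@@H]1CC[C@@](C)(O)C(=O)C1 | intermediate
5 | (2R,5R)-2-methyl-5-(prop-1-en-2-yl)-2-(triethylsilyloxy)cyclohexan-1-one | C=C(C)[C@@H]1CC[C@@](C)(O[Si](CC)(CC)CC)C(=O)C1 | intermediate
6 | (R)-(−)-linalool, (3R)-3,7-dimethylocta-1,6-dien-3-ol | C=C[C@@](O)(C)CCC=C(C)C | starting material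
7 | (2E,6R)-2,6-dimethylocta-2,7-diene-1,6-diol | C=C[C@@](O)(C)CC/C=C(\C)CO | intermediate
8 | (3R)-5-[(2R,3R)-3-(hydroxymethyl)-3-methyloxiran-2-yl]-3-methylpent-1-en-3-ol | C=C[C@@](O)(C)CC[C@H]1O[C@]1(C)CO | intermediate (not isolated)
9 | (2R)-2-[(2S,5R)-5-ethenyl-5-methyloxolan-2-yl]propane-1,2-diol | C=C[C@@]1(C)CC[C@H](O1)[C@](C)(O)CO | intermediate
10 | (2R)-2-[(2S,5R)-5-ethenyl-5-methyloxolan-2-yl]-2-hydroxypropyl 4-methylbenzenesulfonate | C=C[C@@]1(C)CC[C@H](O1)[C@](C)(O)COS(=O)(=O)c1ccc(C)cc1 | intermediate (not isolated)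
11 | (2S,5R)-5-ethenyl-5-methyl-2-[(2R)-2-methyloxiran-2-yl]oxolane | C=C[C@@]1(C)CC[C@H](O1)[C@@]2(C)CO2 | intermediate
12 | (2R)-2-[(2S,5R)-5-ethenyl-5-methyloxolan-2-yl]hex-4-yn-2-ol | C=C[C@@]1(C)CC[C@H](O1)[C@](C)(O)CC#CC | intermediate
13 | tert-butyl{[(2R)-2-[(2S,5R)-5-ethenyl-5-methyloxolan-2-yl]hex-4-yn-2-yl]oxy}dimethylsilane | C=C[C@@]1(C)CC[C@H](O1)[C@](C)(O[Si](C)(C)C(C)(C)C)CC#CC | intermediate
14 | (2R,5S)-5-[(2R)-2-(tert-butyldimethylsilyloxy)hex-4-yn-2-yl]-2-methyloxolane-2-carbaldehyde | O=C[C@@]1(C)CC[C@H](O1)[C@](C)(O[Si](C)(C)C(C)(C)C)CC#CC | intermediate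
15 | aldol adduct: ketone 5 bearing on C2 the CH(OH) carbon C3 that is bonded to oxolane carbon C4 of 14; epimers at C2 and C3, otherwise 1R,4R,7S,8R,12R | OC(C1C(=O)[C@](C)(O[Si](CC)(CC)CC)CC[C@H]1C(C)=C)[C@@]1(C)CC[C@H](O1)[C@](C)(O[Si](C)(C)C(C)(C)C)CC#CC | intermediate
16 | 2-acylcyclohexanone: 15 with C3 oxidized to the ketone (C2 epimers or enol) | O=C(C1C(=O)[C@](C)(O[Si](CC)(CC)CC)CC[C@H]1C(C)=C)[C@@]1(C)CC[C@H](O1)[C@](C)(O[Si](C)(C)C(C)(C)C)CC#CC | intermediate (not isolated)
17 | methyl (2R,5R)-7-[(2R,5S)-5-[(2R)-2-(tert-butyldimethylsilyloxy)hex-4-yn-2-yl]-2-methyloxolan-2-yl]-2-methyl-7-oxo-5-(prop-1-en-2-yl)-2-(triethylsilyloxy)heptanoate | C=C(C)[C@H](CC[C@](O[Si](CC)(CC)CC)(C)C(=O)OC)CC(=O)[C@@]1(C)CC[C@H](O1)[C@](C)(O[Si](C)(C)C(C)(C)C)CC#CC | intermediate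
18 | 17 with the C3 ketone reduced to the (3S)-alcohol [(7S)-7-hydroxy heptanoate] | C=C(C)[C@H](CC[C@](O[Si](CC)(CC)CC)(C)C(=O)OC)C[C@H](O)[C@@]1(C)CC[C@H](O1)[C@](C)(O[Si](C)(C)C(C)(C)C)CC#CC | intermediate
19 | 18 as its tert-butyldimethylsilyl ether at O3 | C=C(C)[C@H](CC[C@](O[Si](CC)(CC)CC)(C)C(=O)OC)C[C@H](O[Si](C)(C)C(C)(C)C)[C@@]1(C)CC[C@H](O1)[C@](C)(O[Si](C)(C)C(C)(C)C)CC#CC | intermediate
20 | aldehyde: 19 with CHO in place of CO2CH3 at C11 | C=C(C)[C@H](CC[C@](O[Si](CC)(CC)CC)(C)C=O)C[C@H](O[Si](C)(C)C(C)(C)C)[C@@]1(C)CC[C@H](O1)[C@](C)(O[Si](C)(C)C(C)(C)C)CC#CC | intermediate (not isolated)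
21 | terminal alkyne: 19 with C≡CH in place of CO2CH3 (C11≡CH on C12); 1R,3S,4R,7S,8R,12R | C=C(C)[C@H](CC[C@](O[Si](CC)(CC)CC)(C)C#C)C[C@H](O[Si](C)(C)C(C)(C)C)[C@@]1(C)CC[C@H](O1)[C@](C)(O[Si](C)(C)C(C)(C)C)CC#CC | intermediate
22 | allylic alcohol: 21 with CH2OH in place of the isopropenyl CH3 | C=C(CO)[C@H](CC[C@](O[Si](CC)(CC)CC)(C)C#C)C[C@H](O[Si](C)(C)C(C)(C)C)[C@@]1(C)CC[C@H](O1)[C@](C)(O[Si](C)(C)C(C)(C)C)CC#CC | intermediate (not isolated)
23 | enal: 21 with CHO (C16) in place of the isopropenyl CH3 | C=C(C=O)[C@H](CC[C@](O[Si](CC)(CC)CC)(C)C#C)C[C@H](O[Si](C)(C)C(C)(C)C)[C@@]1(C)CC[C@H](O1)[C@](C)(O[Si](C)(C)C(C)(C)C)CC#CC | intermediate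
24 | acrylic acid: 23 oxidized to CO2H at C16 | C=C(C(=O)O)[C@H](CC[C@](O[Si](CC)(CC)CC)(C)C#C)C[C@H](O[Si](C)(C)C(C)(C)C)[C@@]1(C)CC[C@H](O1)[C@](C)(O[Si](C)(C)C(C)(C)C)CC#CC | intermediate
25 | hydroxy acid: 24 without the triethylsilyl group (free tertiary O12–H) | C=C(C(=O)O)[C@H](CC[C@](O)(C)C#C)C[C@H](O[Si](C)(C)C(C)(C)C)[C@@]1(C)CC[C@H](O1)[C@](C)(O[Si](C)(C)C(C)(C)C)CC#CC | intermediate
26 | mixed anhydride of 25 with 2,4,6-trichlorobenzoic acid | C=C(C(=O)OC(=O)c1c(Cl)cc(Cl)cc1Cl)[C@H](CC[C@](O)(C)C#C)C[C@H](O[Si](C)(C)C(C)(C)C)[C@@]1(C)CC[C@H](O1)[C@](C)(O[Si](C)(C)C(C)(C)C)CC#CC | intermediate (not isolated)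
27 | (4R,7R)-7-ethynyl-7-methyl-3-methylidene-4-{(2S)-2-(tert-butyldimethylsilyloxy)-2-[(2R,5S)-5-[(2R)-2-(tert-butyldimethylsilyloxy)hex-4-yn-2-yl]-2-methyloxolan-2-yl]ethyl}oxepan-2-one | C=C1C(=O)O[C@](C#C)(C)CC[C@@H]1C[C@H](O[Si](C)(C)C(C)(C)C)[C@@]1(C)CC[C@H](O1)[C@](C)(O[Si](C)(C)C(C)(C)C)CC#CC | intermediate
28 | cycloalkyne: 14-membered carbocycle with C10≡C11, oxolane (C4–O–C7), ε-lactone (C12–O–C16), O3 and O8 as tert-butyldimethylsilyl ethers; 1R,3S,4R,7S,8R,12R | C=C1C(=O)O[C@]2(C)CC[C@@H]1C[C@H](O[Si](C)(C)C(C)(C)C)[C@@]1(C)CC[C@H](O1)[C@](C)(O[Si](C)(C)C(C)(C)C)CC#C2 | intermediate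
29 | cycloalkyne diol: 28 with free O3–H and O8–H | C=C1C(=O)O[C@]2(C)CC[C@@H]1C[C@H](O)[C@@]1(C)CC[C@H](O1)[C@](C)(O)CC#C2 | intermediate
30 | cyclic enol ether: 29 after addition of O8 to C11 (2,3-dihydrofuran O8–C11=C10 across the ring) | C=C1C(=O)O[C@]2(C)CC[C@@H]1C[C@H](O)[C@@]1(C)CC[C@H](O1)[C@@]1(C)CC=C2O1 | intermediate (not isolated)
31 | CNP0266269.2, (1R,3S,4R,7S,8R,12R)-3,8-dihydroxy-11-oxo-4,7-epoxycembr-15(17)-en-16,12-olide | C=C1C(=O)O[C@]2(C)CC[C@@H]1C[C@H](O)[C@@]1(C)CC[C@H](O1)[C@](C)(O)CCC2=O | target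

**Totals**

Total step count: 22. Longest linear sequence: 18 steps (steps 5–10 from (R)-linalool, then steps 11–22).

**Steps most likely to fail**

Step 20 (ring-closing alkyne metathesis). The terminal alkyne can divert the catalyst (deprotonative loss of the alkylidyne, alkyne polymerization), and ring closure at the hindered propargylic carbon may then lose against oligomerization. Fallback, which replaces the terminal alkyne by an internal one: setting out from 27, iodination of the terminal alkyne (N-iodosuccinimide, AgNO3 cat., acetone) should give the iodoalkyne F1. Negishi coupling with MeZnCl (Pd(PPh3)4, THF) should give the methyl-capped diyne F2. Metathesis of F2 with the same molybdenum alkylidyne expels but-2-yne and comes back to the route at 28.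

Step 19 (lactonization). Acyl transfer to the hindered tertiary hydroxyl may be slower than intermolecular anhydride and oligo-ester formation or conjugate addition of DMAP to the activated acrylate. Fallback, which closes the macrocycle first and the lactone second: setting out from 24, silylation of the acid (Et3SiCl, imidazole, CH2Cl2) gives the silyl ester F3. Ring-closing alkyne metathesis then gives the cycloalkyne F4, in which the 14-membered ring holds O12 next to C16. PPTS in MeOH removes both triethylsilyl groups to give the cycloalkyne hydroxy acid F5. Yamaguchi activation to the mixed anhydride F6 then only has to close the lactone across the ring, which comes back to the route at 28.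

Step 12 (oxidation and retro-Claisen cleavage). Methoxide may attack the side-chain carbonyl C3 instead of the ring carbonyl C11 (loss of the acyl group, return to 5), or the ring may close again under the reversible conditions. Fallback, which opens the ring before the union while only one carbonyl is present: setting out from 5, sulfonylation of the lithium enolate (LiN(i-Pr)2, then PhSO2F, THF, −78 °C) gives the ring keto sulfone F7. LiOH in aqueous THF opens the ring to the sulfonyl acid F8. Its dianion (n-BuLi, 2 equiv, THF, −78 °C) adds to aldehyde 14 to give the hydroxy sulfone F9. Dess–Martin oxidation gives the acyclic keto sulfone F10, and SmI2 in THF–MeOH removes the sulfonyl group to give the keto acid F11. Esterification of F11 with Me3SiCHN2 comes back to the route at 17.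

Further compounds
F1 | step 20 | iodoalkyne: 27 with C≡C–I in place of C≡C–H on C12 | C=C1C(=O)O[C@](C#CI)(C)CC[C@@H]1C[C@H](O[Si](C)(C)C(C)(C)C)[C@@]1(C)CC[C@H](O1)[C@](C)(O[Si](C)(C)C(C)(C)C)CC#CC
F2 | step 20 | methyl-capped diyne: 27 with C≡C–CH3 in place of C≡C–H on C12 | C=C1C(=O)O[C@](C#CC)(C)CC[C@@H]1C[C@H](O[Si](C)(C)C(C)(C)C)[C@@]1(C)CC[C@H](O1)[C@](C)(O[Si](C)(C)C(C)(C)C)CC#CC
F3 | step 19 | triethylsilyl ester of acid 24 | C=C(C(=O)O[Si](CC)(CC)CC)[C@H](CC[C@](O[Si](CC)(CC)CC)(C)C#C)C[C@H](O[Si](C)(C)C(C)(C)C)[C@@]1(C)CC[C@H](O1)[C@](C)(O[Si](C)(C)C(C)(C)C)CC#CC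
F4 | step 19 | cycloalkyne silyl ester: 14-membered ring with C10≡C11, acrylic triethylsilyl ester on C1, O12 triethylsilyl ether, O3 and O8 tert-butyldimethylsilyl ethers | C=C(C(=O)O[Si](CC)(CC)CC)[C@@H]1CC[C@](O[Si](CC)(CC)CC)(C)C#CC[C@@](C)(O[Si](C)(C)C(C)(C)C)[C@@H]2CC[C@@](C)(O2)[C@@H](O[Si](C)(C)C(C)(C)C)C1
F5 | step 19 | cycloalkyne hydroxy acid: F4 with free CO2H and free O12–H | C=C(C(=O)O)[C@@H]1CC[C@](O)(C)C#CC[C@@](C)(O[Si](C)(C)C(C)(C)C)[C@@H]2CC[C@@](C)(O2)[C@@H](O[Si](C)(C)C(C)(C)C)C1
F6 | step 19 | mixed anhydride of F5 with 2,4,6-trichlorobenzoic acid | C=C(C(=O)OC(=O)c3c(Cl)cc(Cl)cc3Cl)[C@@H]1CC[C@](O)(C)C#CC[C@@](C)(O[Si](C)(C)C(C)(C)C)[C@@H]2CC[C@@](C)(O2)[C@@H](O[Si](C)(C)C(C)(C)C)C1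
F7 | step 12 | ring keto sulfone: ketone 5 with a phenylsulfonyl group on C2 (C2 epimers) | C=C(C)[C@@H]1CC[C@@](C)(O[Si](CC)(CC)CC)C(=O)C1S(=O)(=O)c1ccccc1
F8 | step 12 | sulfonyl acid: ring-opened F7, C11 carboxylic acid on C12 (OSiEt3), CH2SO2Ph (C2) on C1 | OC(=O)[C@](C)(O[Si](CC)(CC)CC)CC[C@H](CS(=O)(=O)c1ccccc1)C(C)=C
F9 | step 12 | hydroxy sulfone: adduct of the F8 dianion to aldehyde 14 (epimers at C2 and C3) | OC(=O)[C@](C)(O[Si](CC)(CC)CC)CC[C@H](C(C(O)[C@@]1(C)CC[C@H](O1)[C@](C)(O[Si](C)(C)C(C)(C)C)CC#CC)S(=O)(=O)c1ccccc1)C(C)=C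
F10 | step 12 | acyclic keto sulfone: F9 with C3 oxidized to the ketone | OC(=O)[C@](C)(O[Si](CC)(CC)CC)CC[C@H](C(C(=O)[C@@]1(C)CC[C@H](O1)[C@](C)(O[Si](C)(C)C(C)(C)C)CC#CC)S(=O)(=O)c1ccccc1)C(C)=C
F11 | step 12 | keto acid: the free carboxylic acid of methyl ester 17 | OC(=O)[C@](C)(O[Si](CC)(CC)CC)CC[C@H](CC(=O)[C@@]1(C)CC[C@H](O1)[C@](C)(O[Si](C)(C)C(C)(C)C)CC#CC)C(C)=C
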